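## The problem

Target 11 is a 4-aryl-3,4-dihydrocoumarin (chroman-2-one), and chroman-2-one numbering is used throughout, also for open-chain precursors. Lactone ring B is fused through C4a–C8a to ring A, which carries free hydroxyls at C5 and C7 and a 3-phenylpropanoyl group at C8; ring C, a 4-hydroxyphenyl group, sits on C4. C4 is the only stereocentre and is S. It is benzylic to two electron-rich arenes, and nothing else in the molecule can relay chirality to it, so a reagent or catalyst must set it. Ring A is an acylphloroglucinol whose three oxygens differ only by their neighbours. Ring B must close onto O1, the oxygen flanked by the acyl-bearing C8, and not onto the C5 oxygen, which flanks C4a equally well. The aryl ester of ring B opens with alkoxides and alcoholic base, and the ring-opened form can lose its configuration through an ortho-quinone methide. The free acylphloroglucinol is prone to C-alkylation and oxidation, so the phenols should be unveiled last and under neutral conditions. The enabling feature is that C2 is a single carbonyl carbon held between C3 and O1. Removing it as carbon monoxide turns ring B into a 2-(1-arylvinyl)phenol, with C3 as the alkene terminus and C4 as a prochiral 1,1-diaryl-substituted alkene carbon. One hydrometalation followed by carbonylation can then make both bonds to C2, close ring B and set C4 in one operation.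

## Retrosynthesis

**11 to 10.** The three phenolic O–H bonds of 11 are traced back to O–benzyl bonds in lactone 10. Benzyl is preferred over methyl (cleavage needs strong Lewis acids beside a lactone), over acetals (they would not survive the acid co-catalyst of the key step) and over silyl ethers (lost under aqueous base in the cross-coupling). The forward step must cleave three aryl benzyl ethers without reducing the aryl ketone, opening the lactone or touching C4.

**10 to 8 and 9.** The bonds C2–C3 and C2–O1 are cut, releasing carbon monoxide 9 and the achiral 2-(1-arylvinyl)phenol 8. Neighbouring cuts are weaker. Cutting C4–aryl (aryl addition to a coumarin) forms one bond and needs the coumarin first. Cutting C4a–C4 (hydroarylation of a cinnamic acid by the phenol) controls neither configuration nor the ring A site. Cutting O1–C2 alone shifts the stereocentre to an earlier step. The chosen cut removes a ring, two skeletal bonds and the only stereocentre together. The forward reaction must add hydride to C4 on one face, place the metal on C3, insert 9 and be captured by O1. Alkene 8 therefore carries exactly one free hydroxyl, the one on C8a.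

**8 to 5 and 7.** The C4a–C4 bond between ring A and the alkene is cut to aryl iodide 5 and alkenylboronate 7. The shorter alternative, acid-promoted addition of phenol 4 to alkyne 6, is set aside for three reasons:
- the diarylethene formed is more acid-sensitive than the alkyne consumed;
- the choice between C4a and C6 would rest on electronics alone;
- a second arene can add to the product.

Methylenation of a benzophenone fails because a second ketone is present. Cross-coupling fixes the site by the halogen and runs under base. It must join two hindered partners in the presence of a free phenol and an enolisable ketone.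

**7 to 6.** The C–B bond is cut to terminal alkyne 6. The forward reaction must place boron on the internal alkyne carbon.

**5 to 4.** The C4a–I bond is cut to phenol 4. The forward reaction must iodinate C4a (between the free hydroxyl and a benzyloxy group) and not C6 (between two benzyloxy groups).

**4 to 3.** Two O–benzyl bonds are cut to trihydroxy ketone 3. The forward reaction must leave one of the two hydroxyls ortho to the ketone free. The hydrogen bond to the carbonyl allows this, and the two ortho hydroxyls are equivalent, so no isomer can arise.

**3 to 1 and 2.** The C8–acyl bond is cut to phloroglucinol 1 and acid chloride 2. Ring A is threefold symmetric at this stage, so the acylation has no regiochemical question and the whole carbon skeleton of ring A is bought.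

## Roads not taken

Alternative 1: Ring A is made last, from a 4-methoxy-2-pyrone; the cut is C8–C8a.
- Forward step: methoxide, as its magnesium salt in methanol, opens the pyrone at its lactone carbonyl. The carbanion between the two side-chain ketones condenses onto the new ester, and enolisation gives A1, methyl (S)-3-[2,4-dihydroxy-6-methoxy-3-(3-phenylpropanoyl)phenyl]-3-(4-methoxyphenyl)propanoate.
- Merit: every ring A oxygen is differentiated from the acyclic stage. No selective etherification of a symmetric triol and no site-selective halogenation is needed. Lactonisation is unambiguous, because only the C8a hydroxyl is next to the propanoate chain. In this respect it is better than the chosen plan.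
- Weak points: the step closes ring A only and creates no stereocentre, so C4 must be set by a separate asymmetric reaction and then carried through methoxide treatment. The pyrone with its diketone chain needs a long linear sequence. Two methyl ethers must finally be cleaved with a strong Lewis acid beside the lactone and the acylphloroglucinol.
- Comparison: the chosen plan sets against the better oxygen differentiation a hydrogen-bond-controlled benzylation and a phenol-directed iodination, both with close precedent. It gains a route of seven steps in which ring B and C4 arise together and the end is a neutral hydrogenolysis.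

Alternative 2: Ring A is built around a preformed stereocentre by Danheiser benzannulation; the cuts are C4a–C8a and C5–C6.
- Forward step: heating a silyl ynol ether that carries C4 with a 3-ethoxycyclobutenone that carries the C8 side chain opens the cyclobutenone to a vinylketene. Cycloaddition, ring opening and six-electron electrocyclisation then give A2, methyl (S)-3-[4-(benzyloxy)phenyl]-3-{3-[1-(tert-butyldimethylsilyloxy)-3-phenylpropyl]-4-ethoxy-2-hydroxy-6-(triisopropylsilyloxy)phenyl}propanoate.
- Merit: a hexasubstituted arene forms with complete regiocontrol in one metal-free step. The phenol is free only at C8a, and the assembly is convergent. Regiocontrol on ring A is at least as good as in the chosen plan.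
- Weak points: the stereocentre must be made earlier and survive the strongly basic formation of the ynol ether at a propargylic, benzylic position. The C8 chain arrives as a silyl-protected carbinol, which adds an uncontrolled stereocentre and a later oxidation. The C7 ethyl ether needs a boron trihalide at the end. At least five operations follow the annulation.
- Comparison: the chosen plan reaches the same single-free-phenol pattern by ordinary phenol chemistry and needs no chiral building block.

Alternative 3: The acyl group and the C8a oxygen are introduced together by aryne insertion; the cuts are C8–acyl and C8a–O.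
- Forward step: fluoride generates the C8–C8a aryne from a silyl triflate. The carboxylate oxygen adds to C8a, the aryl anion at C8 attacks the acyl carbon, and the product is A3, (S)-1-[4,6-bis(benzyloxy)-3-{1-[4-(benzyloxy)phenyl]-3-(triisopropylsilyloxy)propyl}-2-hydroxyphenyl]-3-phenylpropan-1-one. The acid partner is A4, 3-phenylpropanoic acid.
- Merit: the ketone and the only free phenol appear in one mild step, exactly where the chosen plan needs them. The C7 benzyloxy group directs the oxygen nucleophile to the remote aryne carbon. No selective benzylation is required.
- Weak points: protonation of the aryl anion by A4 competes and gives the aryl ester. C8a is shielded by the branched substituent on C4a. The aryne precursor is a pentasubstituted arene that already carries the stereocentre. No ring is closed. Desilylation, oxidation to the acid, lactonisation and debenzylation remain.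
- Comparison: the chosen plan needs a regioselective iodination that this road avoids, but it forms the stereocentre and ring B catalytically from an achiral alkene.

Key step: step 6

Assumption: the ligand in step 6 is the one that gives the configuration drawn. A trial run must show which antipode gives the 4S lactone.

## Route

Step 1
Reactants: 1 phloroglucinol; 2 3-phenylpropanoyl chloride
Product: 3 1-(2,4,6-trihydroxyphenyl)-3-phenylpropan-1-one
Conditions: AlCl3 (3.5 equiv), PhNO2–CH2Cl2, 0 to 50 °C; then ice, aq. HCl
Reagents that add atoms: none
Why: Friedel–Crafts acylation; all ring carbons of 1 are equivalent, any O-acylated material returns to the C-acyl product by Fries rearrangement under AlCl3, and the first acyl group deactivates the ring against a second.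

Step 2
Reactants: 3 1-(2,4,6-trihydroxyphenyl)-3-phenylpropan-1-one
Product: 4 1-[2,4-bis(benzyloxy)-6-hydroxyphenyl]-3-phenylpropan-1-one
Conditions: BnBr (2.1 equiv), K2CO3 (2.2 equiv), DMF, 0 °C to rt
Reagents that add atoms: benzyl bromide, BrCc1ccccc1
Why: Williamson ether synthesis; the para hydroxyl and one ortho hydroxyl are alkylated, while the remaining ortho hydroxyl is held in a hydrogen bond to the ketone and is a poor nucleophile with a weak base, as is usual for 2,4,6-trihydroxyphenyl ketones.

Step 3
Reactants: 4 1-[2,4-bis(benzyloxy)-6-hydroxyphenyl]-3-phenylpropan-1-one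
Product: 5 1-[4,6-bis(benzyloxy)-2-hydroxy-3-iodophenyl]-3-phenylpropan-1-one
Conditions: NIS (1.05 equiv), cat. TFA, MeCN, 0 °C to rt
Reagents that add atoms: N-iodosuccinimide, O=C1CCC(=O)N1I
Why: Electrophilic aromatic iodination; the position ortho to the free, hydrogen-bonded phenol and para to a benzyloxy group (future C4a) is the site halogenated in closely related 2-hydroxy-4,6-dialkoxyphenyl ketones, and one equivalent of reagent should leave C6 untouched.

Step 4
Reactants: 6 1-(benzyloxy)-4-ethynylbenzene
Product: 7 2-{1-[4-(benzyloxy)phenyl]ethenyl}-4,4,5,5-tetramethyl-1,3,2-dioxaborolane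
Conditions: CuCl (5 mol %), SIMes·HCl (5 mol %), NaOt-Bu (10 mol %), B2pin2 (1.1 equiv), MeOH (2 equiv), THF, −40 °C
Reagents that add atoms: bis(pinacolato)diboron, CC1(C)OB(OC1(C)C)B1OC(C)(C)C(C)(C)O1
Why: Copper-catalysed protoboration of a terminal alkyne; with an N-aryl carbene ligand the Cu–B bond adds syn with boron on the internal carbon of an aryl alkyne, and methanol protonates the alkenylcopper to give the 1,1-disubstituted alkenylboronate.

Step 5
Reactants: 5 1-[4,6-bis(benzyloxy)-2-hydroxy-3-iodophenyl]-3-phenylpropan-1-one; 7 2-{1-[4-(benzyloxy)phenyl]ethenyl}-4,4,5,5-tetramethyl-1,3,2-dioxaborolane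
Product: 8 1-[4,6-bis(benzyloxy)-3-{1-[4-(benzyloxy)phenyl]ethenyl}-2-hydroxyphenyl]-3-phenylpropan-1-one
Conditions: Pd(OAc)2 (5 mol %), SPhos (10 mol %), K3PO4 (3 equiv), toluene–H2O (10:1), 80 °C
Reagents that add atoms: none
Why: Suzuki–Miyaura coupling; the SPhos complex of zerovalent palladium inserts into the hindered C–I bond and joins di-ortho-substituted partners, 2-iodophenols couple without protection, and the basic medium spares the acid-sensitive 1,1-diarylethene.

Step 6
Reactants: 8 1-[4,6-bis(benzyloxy)-3-{1-[4-(benzyloxy)phenyl]ethenyl}-2-hydroxyphenyl]-3-phenylpropan-1-one; 9 carbon monoxide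
Product: 10 (4S)-5,7-bis(benzyloxy)-4-[4-(benzyloxy)phenyl]-8-(3-phenylpropanoyl)-3,4-dihydro-2H-chromen-2-one
Conditions: Pd(OAc)2 (5 mol %), DTBM-SEGPHOS (6 mol %, antipode chosen for 4S), TsOH·H2O (10 mol %), CO (20 bar), toluene, 60 °C
Reagents that add atoms: none
Why: This is a palladium-catalysed asymmetric intramolecular hydroalkoxycarbonylation of a 2-(1-arylvinyl)phenol, a known route to 4-aryl-3,4-dihydrocoumarins. Pd(OAc)2, the bisphosphine, CO and TsOH generate a cationic divalent palladium hydride, which adds across the alkene with hydride on the diaryl-substituted carbon (C4) and palladium on the terminal carbon (C3), because a tertiary dibenzylic alkylpalladium is too hindered to form or to carbonylate. CO inserts into the C3–Pd bond to make C2–C3, and the neighbouring phenol oxygen attacks the acylpalladium in a 6-exo-trig acyl substitution that makes C2–O1, closes ring B and returns the hydride. C4 is set under catalyst control by the chiral bisphosphine, which chooses the alkene face that receives hydride. The substrate helps because ring A, substituted at both ortho positions, is twisted out of the alkene plane while ring C can lie in it, so the two aryl groups look very different to the ligand. The regiochemistry of hydropalladation is secured by the 1,1-disubstitution, and there is no allylic hydrogen, so the alkene cannot migrate. The site of ring closure is secured by the protecting-group pattern, since O1 is the only free hydroxyl and the C5 oxygen cannot compete.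

Step 7
Reactants: 10 (4S)-5,7-bis(benzyloxy)-4-[4-(benzyloxy)phenyl]-8-(3-phenylpropanoyl)-3,4-dihydro-2H-chromen-2-one
Product: 11 (4S)-5,7-dihydroxy-4-(4-hydroxyphenyl)-8-(3-phenylpropanoyl)-3,4-dihydro-2H-chromen-2-one
Conditions: H2 (1 atm), 10% Pd/C, EtOAc, rt
Reagents that add atoms: none
Why: Hydrogenolysis of three aryl benzyl ethers; all bonds to C4 are C–C or C–H bonds and are not cleaved, the hindered hydrogen-bonded aryl ketone is reduced far more slowly than O-benzyl groups are removed, and a non-nucleophilic solvent keeps the aryl lactone closed, so C4 stays S.

## Compound list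

1 | phloroglucinol (benzene-1,3,5-triol) | Oc1cc(O)cc(O)c1 | starting material
2 | 3-phenylpropanoyl chloride | O=C(Cl)CCc1ccccc1 | starting material
3 | 1-(2,4,6-trihydroxyphenyl)-3-phenylpropan-1-one | O=C(CCc1ccccc1)c1c(O)cc(O)cc1O | intermediate
4 | 1-[2,4-bis(benzyloxy)-6-hydroxyphenyl]-3-phenylpropan-1-one | O=C(CCc1ccccc1)c1c(O)cc(OCc2ccccc2)cc1OCc1ccccc1 | intermediate
5 | 1-[4,6-bis(benzyloxy)-2-hydroxy-3-iodophenyl]-3-phenylpropan-1-one | O=C(CCc1ccccc1)c1c(O)c(I)c(OCc2ccccc2)cc1OCc1ccccc1 | intermediate
6 | 1-(benzyloxy)-4-ethynylbenzene | C#Cc1ccc(OCc2ccccc2)cc1 | starting material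
7 | 2-{1-[4-(benzyloxy)phenyl]ethenyl}-4,4,5,5-tetramethyl-1,3,2-dioxaborolane | C=C(B1OC(C)(C)C(C)(C)O1)c1ccc(OCc2ccccc2)cc1 | intermediate
8 | 1-[4,6-bis(benzyloxy)-3-{1-[4-(benzyloxy)phenyl]ethenyl}-2-hydroxyphenyl]-3-phenylpropan-1-one | C=C(c1ccc(OCc2ccccc2)cc1)c1c(OCc2ccccc2)cc(OCc2ccccc2)c(C(=O)CCc2ccccc2)c1O | intermediate
9 | carbon monoxide | [C-]#[O+] | starting material
10 | (4S)-5,7-bis(benzyloxy)-4-[4-(benzyloxy)phenyl]-8-(3-phenylpropanoyl)-3,4-dihydro-2H-chromen-2-one | O=C1C[C@@H](c2ccc(OCc3ccccc3)cc2)c2c(OCc3ccccc3)cc(OCc3ccccc3)c(C(=O)CCc3ccccc3)c2O1 | intermediate
11 | (4S)-5,7-dihydroxy-4-(4-hydroxyphenyl)-8-(3-phenylpropanoyl)-3,4-dihydro-2H-chromen-2-one | O=C1C[C@@H](c2ccc(O)cc2)c2c(O)cc(O)c(C(=O)CCc3ccccc3)c2O1 | target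

## Step count and risks

Total: 7 steps. Longest linear sequence: 6 steps (1, 2, 3, 5, 6, 7); step 4 prepares the coupling partner.

**Step 6 (key step).**
- Most likely failure: poor enantioface discrimination or slow turnover on an alkene whose ring A is hindered on both sides.
- The acid co-catalyst may protonate the very electron-rich diarylethene and cause oligomerisation.
- The phenol is tied up in a hydrogen bond to the ketone, so capture of the acylpalladium may be slow.
- The twisted conformers of 8 are mirror images and must interconvert faster than catalysis; the small ortho hydroxyl should allow this.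
- Fallback (from 5, returning at 10): the stereocentre is made by rhodium-catalysed conjugate arylation of a coumarin. Heck reaction of 5 with ethyl acrylate (Pd(OAc)2, P(o-tol)3, Et3N, DMF, 90 °C) should give ethyl (E)-3-[4,6-bis(benzyloxy)-2-hydroxy-3-(3-phenylpropanoyl)phenyl]prop-2-enoate F1. E to Z isomerisation with lactonisation (365 nm light, or catalytic n-Bu3P in warm toluene) should give 5,7-bis(benzyloxy)-8-(3-phenylpropanoyl)-2H-chromen-2-one F2. Hayashi–Miyaura addition of 4-(benzyloxy)phenylboronic acid (Rh(acac)(C2H4)2, the SEGPHOS antipode that gives 4S, dioxane–H2O, 60 °C) then forms the C4–aryl bond and gives 10. This is known chemistry on coumarins and costs two more steps.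

**Step 3 (iodination).**
- Most likely failure: loss of site selectivity. C6 lies between two benzyloxy groups and para to the phenol and is also strongly activated, so iodination there or twofold iodination may compete.
- Fallback (from 3, returning at 11): symmetry removes the question. Monobenzylation of 3 at the para, non-chelated hydroxyl (BnBr 1 equiv, NaHCO3, DMF) should give 1-[4-(benzyloxy)-2,6-dihydroxyphenyl]-3-phenylpropan-1-one F3. Its two open ring positions are equivalent, so NIS can give only 1-[4-(benzyloxy)-2,6-dihydroxy-3-iodophenyl]-3-phenylpropan-1-one F4. Coupling with 7 as in step 5 should give 1-[4-(benzyloxy)-3-{1-[4-(benzyloxy)phenyl]ethenyl}-2,6-dihydroxyphenyl]-3-phenylpropan-1-one F5. In F5 only one free hydroxyl is next to the alkene and the other flanking oxygen is benzylated, so carbonylation as in step 6 can close ring B only to (4S)-5-(benzyloxy)-4-[4-(benzyloxy)phenyl]-7-hydroxy-8-(3-phenylpropanoyl)-3,4-dihydro-2H-chromen-2-one F6. Hydrogenolysis as in step 7 gives 11. The price is a monobenzylation that must be stopped after one ether.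

**Step 4 (protoboration).**
- Most likely failure: erosion of internal selectivity. An electron-donating para substituent on the aryl alkyne lowers the preference for boron on the internal carbon, so the linear boronate may form alongside 7.
- Fallback (from 6, returning at 7): the same electron-rich aryl group makes ionic addition strictly Markovnikov. HBr made in the flask (TMSBr, MeOH, CH2Cl2, −40 °C) should give 1-(benzyloxy)-4-(1-bromoethenyl)benzene F7. Miyaura borylation (B2pin2, PdCl2(PPh3)2, PPh3, KOPh, toluene, 50 °C) gives 7.

**Step 5 (Suzuki–Miyaura coupling).**
- Most likely failure: slow transmetalation between an aryl iodide flanked by two oxygen substituents and a branched alkenylboronate. Protodeboronation of 7 and reduction of the C–I bond could then take over.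
- Fallback (from 5, returning at 8): a Barluenga coupling replaces the boron partner by a carbene precursor. Commercial 4'-(benzyloxy)acetophenone and tosylhydrazide (MeOH, 60 °C) give N'-{1-[4-(benzyloxy)phenyl]ethylidene}-4-methylbenzenesulfonohydrazide F8. Coupling of F8 with 5 (Pd2(dba)3, XPhos, LiOt-Bu, dioxane, 100 °C) proceeds by palladium carbene formation, aryl migration and β-hydride elimination and gives 8 directly.

**Step 7 (hydrogenolysis).**
- Most likely failure: over-reduction of the aryl ketone once the phenols are free, or stalling at the hindered C5 ether. Prolonged reaction then risks opening the lactone.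
- Fallback (from 10, returning at 11): non-reductive debenzylation with BCl3 and pentamethylbenzene as benzyl cation scavenger (CH2Cl2, −78 °C). It leaves the ketone untouched and passes through no new compound (F0).

## Further compounds

F1 | step 6 | ethyl (E)-3-[4,6-bis(benzyloxy)-2-hydroxy-3-(3-phenylpropanoyl)phenyl]prop-2-enoate | CCOC(=O)/C=C/c1c(OCc2ccccc2)cc(OCc2ccccc2)c(C(=O)CCc2ccccc2)c1O
F2 | step 6 | 5,7-bis(benzyloxy)-8-(3-phenylpropanoyl)-2H-chromen-2-one | O=C1C=Cc2c(OCc3ccccc3)cc(OCc3ccccc3)c(C(=O)CCc3ccccc3)c2O1
F3 | step 3 | 1-[4-(benzyloxy)-2,6-dihydroxyphenyl]-3-phenylpropan-1-one | O=C(CCc1ccccc1)c1c(O)cc(OCc2ccccc2)cc1O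
F4 | step 3 | 1-[4-(benzyloxy)-2,6-dihydroxy-3-iodophenyl]-3-phenylpropan-1-one | O=C(CCc1ccccc1)c1c(O)cc(OCc2ccccc2)c(I)c1O
F5 | step 3 | 1-[4-(benzyloxy)-3-{1-[4-(benzyloxy)phenyl]ethenyl}-2,6-dihydroxyphenyl]-3-phenylpropan-1-one | C=C(c1ccc(OCc2ccccc2)cc1)c1c(OCc2ccccc2)cc(O)c(C(=O)CCc2ccccc2)c1O
F6 | step 3 | (4S)-5-(benzyloxy)-4-[4-(benzyloxy)phenyl]-7-hydroxy-8-(3-phenylpropanoyl)-3,4-dihydro-2H-chromen-2-one | O=C1C[C@@H](c2ccc(OCc3ccccc3)cc2)c2c(OCc3ccccc3)cc(O)c(C(=O)CCc3ccccc3)c2O1
F7 | step 4 | 1-(benzyloxy)-4-(1-bromoethenyl)benzene | C=C(Br)c1ccc(OCc2ccccc2)cc1
F8 | step 5 | N'-{1-[4-(benzyloxy)phenyl]ethylidene}-4-methylbenzenesulfonohydrazide | CC(=NNS(=O)(=O)c1ccc(C)cc1)c1ccc(OCc2ccccc2)cc1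
F0 | step 7 | none | none
A1 | alternative 1 | methyl (S)-3-[2,4-dihydroxy-6-methoxy-3-(3-phenylpropanoyl)phenyl]-3-(4-methoxyphenyl)propanoate | COC(=O)C[C@@H](c1ccc(OC)cc1)c1c(OC)cc(O)c(C(=O)CCc2ccccc2)c1O
A2 | alternative 2 | methyl (S)-3-[4-(benzyloxy)phenyl]-3-{3-[1-(tert-butyldimethylsilyloxy)-3-phenylpropyl]-4-ethoxy-2-hydroxy-6-(triisopropylsilyloxy)phenyl}propanoate | COC(=O)C[C@@H](c1ccc(OCc2ccccc2)cc1)c1c(O[Si](C(C)C)(C(C)C)C(C)C)cc(OCC)c(C(O[Si](C)(C)C(C)(C)C)CCc2ccccc2)c1O
A3 | alternative 3 | (S)-1-[4,6-bis(benzyloxy)-3-{1-[4-(benzyloxy)phenyl]-3-(triisopropylsilyloxy)propyl}-2-hydroxyphenyl]-3-phenylpropan-1-one | CC(C)[Si](C(C)C)(C(C)C)OCC[C@@H](c1ccc(OCc2ccccc2)cc1)c1c(OCc2ccccc2)cc(OCc2ccccc2)c(C(=O)CCc2ccccc2)c1O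
A4 | alternative 3 | 3-phenylpropanoic acid | O=C(O)CCc1ccccc1
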